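**Retrosynthetic overview**
1. Target 15 comes from its decamethyl ether 14; the tenfold O-demethylation is the last step.
2. 14 is cut at the two diaryl ether bonds (copper-catalysed couplings) into phenol 8 (rings A–B), ring C (12) and phenol 11 (ring D).
3. The A–B biaryl bond of 8 comes from an intermolecular Michael addition of 1,3,5-trimethoxybenzene 4 (the tris-enol-ether form of cyclohexane-1,3,5-trione) to 2,6-dibromo-1,4-benzoquinone 3. The quinone oxygens become O-1 and O-4 of ring B, and the two C–Br bonds become C–OMe.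
4. No ring is built. All four benzene rings are bought, and only ring B passes through the quinone level. The joining order is A+B, then D+C, then AB+CD.

Assumption: the target has no stereocentre, and because ring A is symmetric about the biaryl bond it has no stereogenic axis. It is achiral, so there is no enantiomer to control. Ring B is numbered as in quinone 3, with C1 lying between the two C–Br carbons.

**Step 1**
Reactants: 1 4-methoxyphenol
Product: 2 2,6-dibromo-4-methoxyphenol
Conditions: Br2 (2.05 equiv), CH2Cl2, 0 °C to rt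
Reagents that add atoms: bromine, BrBr
Why: In this electrophilic aromatic bromination the free OH is the stronger director and its para position is blocked, so both bromines enter ortho to OH.

**Step 2**
Reactants: 2 2,6-dibromo-4-methoxyphenol
Product: 3 2,6-dibromo-1,4-benzoquinone
Conditions: PhI(OAc)2 (1.1 equiv), MeCN–H2O 3:1, 0 °C to rt
Reagents that add atoms: water, O
Why: In this oxidative dearomatisation of a 4-methoxyphenol by the trivalent iodine reagent, water adds at the para carbon and loss of methanol gives the p-quinone.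

**Step 3 (key step)**
Reactants: 3 2,6-dibromo-1,4-benzoquinone (2.1 equiv); 4 1,3,5-trimethoxybenzene (1.0 equiv)
Product: 6 2,6-dibromo-3-(2,4,6-trimethoxyphenyl)benzene-1,4-diol, via arylquinone 5 (not isolated)
Conditions: TfOH (10 mol %), CH2Cl2–HFIP 4:1, 0 °C to rt, dark; then Na2S2O4, EtOAc–H2O, rt
Reagents that add atoms: none
Why: In this acid-promoted intermolecular Michael addition the enol-ether carbon of 4 attacks C3 of 3, the unsubstituted β-carbon of the enone whose C1 carbonyl is activated by two flanking bromines; both partners are symmetric so one regioisomer forms, the second equivalent of 3 oxidises the adduct to 5, dithionite returns it to 6, and no stereocentre arises.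

**Step 4**
Reactants: 6 2,6-dibromo-3-(2,4,6-trimethoxyphenyl)benzene-1,4-diol
Product: 7 2,6-dibromo-4-methoxy-3-(2,4,6-trimethoxyphenyl)phenol
Conditions: NaH (2.2 equiv), degassed THF–DMF 4:1, 0 °C, Ar; MeI (1.0 equiv), 0 °C to rt; then 1 M HCl
Reagents that add atoms: iodomethane, CI
Why: In this Williamson methylation of the dianion, the oxyanion between the two bromines is the more stabilised and more hindered one, so one equivalent of MeI reacts at the more basic O-4 oxyanion.

**Step 5**
Reactants: 7 2,6-dibromo-4-methoxy-3-(2,4,6-trimethoxyphenyl)phenol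
Product: 8 2,4,6-trimethoxy-3-(2,4,6-trimethoxyphenyl)phenol (2,2',4,4',6,6'-hexamethoxybiphenyl-3-ol)
Conditions: NaOMe (10 equiv, in MeOH), CuBr (30 mol %), DMF, 110 °C, sealed tube, Ar; then 1 M HCl
Reagents that add atoms: sodium methoxide, [Na+].[O-]C
Why: This Ullmann-type copper-catalysed methoxylation is the standard conversion of 2,6-dibromophenols into 2,6-dimethoxyphenols, and the large excess of methoxide outruns the weakly nucleophilic, hindered phenoxide.

**Step 6**
Reactants: 9 2,4,6-trimethoxybenzaldehyde
Product: 11 2,4,6-trimethoxyphenol, via aryl formate 10 (not isolated)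
Conditions: 30% H2O2 (1.3 equiv), H2SO4 (cat.), MeOH, rt
Reagents that add atoms: hydrogen peroxide, OO
Why: In this acid-catalysed Dakin (Baeyer–Villiger type) oxidation the electron-rich aryl group migrates to oxygen, and formate 10 is methanolysed in the same flask.

**Step 7**
Reactants: 11 2,4,6-trimethoxyphenol; 12 1,3-dibromo-5-methoxybenzene (3 equiv)
Product: 13 1-bromo-3-methoxy-5-(2,4,6-trimethoxyphenoxy)benzene
Conditions: CuI (10 mol %), picolinic acid (20 mol %), K3PO4 (2 equiv), DMSO, 90 °C, Ar
Reagents that add atoms: none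
Why: This Ullmann diaryl ether synthesis uses a catalyst system suited to di-ortho-substituted phenols, and the threefold excess of the symmetric dibromide (recovered afterwards) keeps the reaction at monosubstitution.

**Step 8**
Reactants: 8 2,4,6-trimethoxy-3-(2,4,6-trimethoxyphenyl)phenol; 13 1-bromo-3-methoxy-5-(2,4,6-trimethoxyphenoxy)benzene (1.2 equiv)
Product: 14 decamethyl ether of the target
Conditions: CuI (20 mol %), picolinic acid (40 mol %), K3PO4 (2 equiv), DMSO, 105 °C, Ar
Reagents that add atoms: none
Why: In this second Ullmann diaryl ether synthesis, 8 has a single free OH, 13 has a single C–Br, and all other groups are inert methyl or aryl ethers.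

**Step 9**
Reactants: 14 decamethyl ether of the target
Product: 15 target CNP0260439.0
Conditions: BBr3 (25 equiv), CH2Cl2, −78 °C to rt, 36 h; then H2O, 0 °C; C18 chromatography under Ar
Reagents that add atoms: none
Why: In this Lewis-acid ether cleavage, bromide attacks the methyl carbon of each boron-complexed ArOMe, while the diaryl ether and biaryl bonds offer no sp3 carbon and survive.

**Compound list**
1 | 4-methoxyphenol | COc1ccc(O)cc1 | starting material
2 | 2,6-dibromo-4-methoxyphenol | COc1cc(Br)c(O)c(Br)c1 | intermediate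
3 | 2,6-dibromo-1,4-benzoquinone | O=C1C=C(Br)C(=O)C(Br)=C1 | intermediate
4 | 1,3,5-trimethoxybenzene | COc1cc(OC)cc(OC)c1 | starting material
5 | 2,6-dibromo-3-(2,4,6-trimethoxyphenyl)-1,4-benzoquinone | COc1cc(OC)c(C2=C(Br)C(=O)C(Br)=CC2=O)c(OC)c1 | intermediate
6 | 2,6-dibromo-3-(2,4,6-trimethoxyphenyl)benzene-1,4-diol | COc1cc(OC)c(-c2c(O)cc(Br)c(O)c2Br)c(OC)c1 | intermediate
7 | 2,6-dibromo-4-methoxy-3-(2,4,6-trimethoxyphenyl)phenol | COc1cc(OC)c(-c2c(OC)cc(Br)c(O)c2Br)c(OC)c1 | intermediate
8 | 2,4,6-trimethoxy-3-(2,4,6-trimethoxyphenyl)phenol | COc1cc(OC)c(-c2c(OC)cc(OC)c(O)c2OC)c(OC)c1 | intermediate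
9 | 2,4,6-trimethoxybenzaldehyde | COc1cc(OC)c(C=O)c(OC)c1 | starting material
10 | 2,4,6-trimethoxyphenyl formate | COc1cc(OC)c(OC=O)c(OC)c1 | intermediate
11 | 2,4,6-trimethoxyphenol | COc1cc(OC)c(O)c(OC)c1 | intermediate
12 | 1,3-dibromo-5-methoxybenzene | COc1cc(Br)cc(Br)c1 | starting material
13 | 1-bromo-3-methoxy-5-(2,4,6-trimethoxyphenoxy)benzene | COc1cc(Br)cc(Oc2c(OC)cc(OC)cc2OC)c1 | intermediate
14 | decamethyl ether: 1-methoxy-3-(2,4,6-trimethoxyphenoxy)-5-[2,4,6-trimethoxy-3-(2,4,6-trimethoxyphenyl)phenoxy]benzene | COc1cc(Oc2c(OC)cc(OC)cc2OC)cc(Oc2c(OC)cc(OC)c(-c3c(OC)cc(OC)cc3OC)c2OC)c1 | intermediate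
15 | target, achiral decaphenol | Oc1cc(Oc2c(O)cc(O)cc2O)cc(Oc2c(O)cc(O)c(-c3c(O)cc(O)cc3O)c2O)c1 | target

**Totals:** 9 steps in all. The longest linear sequence is 7 steps (1, 2, 3, 4, 5, 8, 9).

**The three steps most likely to fail**

Step 3. Compound 4 is only a moderate π-nucleophile and 3 is an oxidant, so over-arylation or charge-transfer chemistry could win. The fallback sets out from 3 and comes back at 5, and it swaps the polar addition for a radical Meerwein arylation. Commercial 2,4,6-trimethoxyaniline is diazotised (NaNO2, HBF4, 0 °C) to 2,4,6-trimethoxybenzenediazonium tetrafluoroborate F1. F1 is added to 3 in aqueous DMSO buffered with NaOAc, with a trace of a hydroquinone as initiator. The aryl radical adds at the free C3–H of the quinone and gives 5, which dithionite takes to 6 as before.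

Step 5. The bromide next to the tetra-ortho-substituted biaryl bond may be reduced instead of substituted. The fallback sets out from 7 and comes back at 8, and it replaces copper catalysis by halogen–lithium exchange, which is insensitive to crowding.
- 7 is protected (MOMCl, iPr2NEt) as 1,3-dibromo-5-methoxy-2-(methoxymethoxy)-4-(2,4,6-trimethoxyphenyl)benzene F2.
- n-BuLi is added at −78 °C to F2 with B(OiPr)3 already present. After hydrolysis this gives [5-methoxy-2-(methoxymethoxy)-4-(2,4,6-trimethoxyphenyl)-1,3-phenylene]diboronic acid F3.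
- F3 is oxidised at once (H2O2, NaOH) to 5-methoxy-2-(methoxymethoxy)-4-(2,4,6-trimethoxyphenyl)benzene-1,3-diol F4.
- MeI/K2CO3 gives 1,3,5-trimethoxy-2-(methoxymethoxy)-4-(2,4,6-trimethoxyphenyl)benzene F5, and HCl in MeOH frees 8.

Step 8. Phenol 8 is electron-rich and hindered, and it may oxidise or couple too slowly at 105 °C. The fallback sets out from 13 and comes back at 14, using a metal-free arylation with a diaryliodonium salt near room temperature.
- 13 is lithiated (n-BuLi, −78 °C) and borylated (B(OiPr)3, then acid) to [3-methoxy-5-(2,4,6-trimethoxyphenoxy)phenyl]boronic acid F6.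
- F6 reacts with 4-MeOC6H4I(OAc)2 and BF3·OEt2 at −30 °C. An aqueous NaBF4 wash then gives (4-methoxyphenyl)[3-methoxy-5-(2,4,6-trimethoxyphenoxy)phenyl]iodonium tetrafluoroborate F7.
- The potassium phenoxide of 8 (t-BuOK, THF, rt to 40 °C) takes over the less electron-rich ring C aryl group by ligand coupling and gives 14.

**Further compounds**
F1 | step 3 | 2,4,6-trimethoxybenzenediazonium tetrafluoroborate | COc1cc(OC)c([N+]#N)c(OC)c1.F[B-](F)(F)F
F2 | step 5 | 1,3-dibromo-5-methoxy-2-(methoxymethoxy)-4-(2,4,6-trimethoxyphenyl)benzene | COCOc1c(Br)cc(OC)c(-c2c(OC)cc(OC)cc2OC)c1Br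
F3 | step 5 | [5-methoxy-2-(methoxymethoxy)-4-(2,4,6-trimethoxyphenyl)-1,3-phenylene]diboronic acid | COCOc1c(B(O)O)cc(OC)c(-c2c(OC)cc(OC)cc2OC)c1B(O)O
F4 | step 5 | 5-methoxy-2-(methoxymethoxy)-4-(2,4,6-trimethoxyphenyl)benzene-1,3-diol | COCOc1c(O)cc(OC)c(-c2c(OC)cc(OC)cc2OC)c1O
F5 | step 5 | 1,3,5-trimethoxy-2-(methoxymethoxy)-4-(2,4,6-trimethoxyphenyl)benzene | COCOc1c(OC)cc(OC)c(-c2c(OC)cc(OC)cc2OC)c1OC
F6 | step 8 | [3-methoxy-5-(2,4,6-trimethoxyphenoxy)phenyl]boronic acid | COc1cc(B(O)O)cc(Oc2c(OC)cc(OC)cc2OC)c1
F7 | step 8 | (4-methoxyphenyl)[3-methoxy-5-(2,4,6-trimethoxyphenoxy)phenyl]iodonium tetrafluoroborate | COc1ccc([I+]c2cc(OC)cc(Oc3c(OC)cc(OC)cc3OC)c2)cc1.F[B-](F)(F)F
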